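The route rests on disconnecting the C1–O bond of the phenol, which exposes a mirror-symmetric 5-alkylresorcinol dimethyl ether. In that benzene ring the two C–H carbons flanking the C21 chain (C2 and C6) are equivalent, and each lies para to one methoxy oxygen and ortho to the other; the key step exploits exactly this feature. A single electrophilic oxygen transfer from phthaloyl peroxide should convert one of these C–H bonds into an aryl hydrogen phthalate, with no ring formed and no stereocentre created. The precursor, 1-heneicosyl-3,5-dimethoxybenzene, comes from a Wittig olefination followed by hydrogenation, and a bicarbonate hydrolysis then unmasks the phenol.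

Key step: step 5

Remark: the Wittig step is expected to give a Z-rich mixture of alkene isomers; compound 5 is drawn as the Z isomer, and both isomers converge in step 3.
Remark: the ester cleavage in step 6 is formulated as a hydrolysis, so the departing fragment is counted as phthalic acid.
Remark: phthaloyl peroxide is shock- and heat-sensitive; it should be made on a small scale behind a shield, stored cold and used promptly.

Step 1
Reactants: 1 1-bromoeicosane
Product: 2 eicosyltriphenylphosphonium bromide
Conditions: PPh3 (1.1 equiv), MeCN, reflux, 48 h; trituration with Et2O
Reagents that add atoms: triphenylphosphine, c1ccc(cc1)P(c1ccccc1)c1ccccc1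
Why: SN2 quaternisation of triphenylphosphine by an unhindered primary alkyl bromide is a dependable phosphonium salt formation, and the salt should separate from the unreacted components on trituration.

Step 2
Reactants: 2 eicosyltriphenylphosphonium bromide; 3 3,5-dimethoxybenzaldehyde
Product: 5 (Z)-1-(3,5-dimethoxyphenyl)heneicos-1-ene, via eicosylidenetriphenylphosphorane 4 (not isolated)
Conditions: KOtBu, THF, 0 °C; then 3, 0 °C→rt
Reagents that add atoms: none
Why: Wittig olefination of a non-enolisable aromatic aldehyde with a non-stabilised ylide is reliable, and the alkene geometry is immaterial because the double bond is saturated in the next step.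

Step 3
Reactants: 5 (Z)-1-(3,5-dimethoxyphenyl)heneicos-1-ene
Product: 6 1-heneicosyl-3,5-dimethoxybenzene
Conditions: H2 (1 atm), 10% Pd/C, EtOAc, rt
Reagents that add atoms: none
Why: Heterogeneous catalytic hydrogenation of a disubstituted styrenic alkene is routine, the aryl methyl ethers are inert, and no benzylic C–O bond is present that could be hydrogenolysed.

Step 4
Reactants: 7 phthaloyl chloride
Product: 8 phthaloyl peroxide
Conditions: 2Na2CO3·3H2O2, CH2Cl2, rt; filter, concentrate cold
Reagents that add atoms: sodium percarbonate (carrier of hydrogen peroxide), OO.OO.OO.[Na+].[Na+].[Na+].[Na+].[O-]C([O-])=O.[O-]C([O-])=O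
Why: Twofold nucleophilic acyl substitution of the bis(acid chloride) by hydrogen peroxide released from the percarbonate, with carbonate scavenging the HCl, closes the six-membered cyclic diacyl peroxide, which is the established way to this reagent.

Step 5
Reactants: 6 1-heneicosyl-3,5-dimethoxybenzene; 8 phthaloyl peroxide
Product: 9 2-[(2-heneicosyl-4,6-dimethoxyphenoxy)carbonyl]benzoic acid
Conditions: 8 (1.2 equiv), HFIP/CH2Cl2, 0→23 °C, dark; evaporate, crude 9 carried on
Reagents that add atoms: none
Why: The weak O–O bond of 8 should open as one carboxyl oxygen bonds to C2 (equivalent to C6) of 6, giving a cyclohexadienyl radical paired with the tethered carboxyl radical, which then removes the hydrogen from the attacked carbon and so restores the aromatic ring with the new C–O bond in place (reverse-rebound pathway). The closest known reaction type is the metal-free C–H hydroxylation of alkylated anisoles and dimethoxybenzenes by phthaloyl peroxide in fluorinated alcohols, of which this is a direct application. No ring is closed and no stereocentre is created, so neither a mode of closure nor a controlling element arises. The step needs site selectivity and mono-oxygenation: C2 and C6 are symmetry-equivalent, each para to one methoxyl and ortho to the other and counted twice statistically, whereas C4 is only ortho-activated and wedged between two methoxyls, the same preference that electrophilic bromination and formylation of 5-alkylresorcinol dimethyl ethers show. Once acylated, the new oxygen is a poor donor and no free phenol is present, so a second attack or oxidation to a quinone should be slow. HFIP activates the peroxide by hydrogen bonding and the CH2Cl2 co-solvent keeps the C21 chain in solution.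

Step 6
Reactants: 9 2-[(2-heneicosyl-4,6-dimethoxyphenoxy)carbonyl]benzoic acid
Product: 10 6-heneicosyl-2,4-dimethoxyphenol
Conditions: NaHCO3, THF/H2O (degassed), 40 °C, Ar; then 1 M HCl to pH 4
Reagents that add atoms: none
Why: Ester hydrolysis with intramolecular assistance by the ortho carboxylate makes this aryl ester labile enough for bicarbonate, a pH at which the phenol stays protonated and the methyl ethers are untouched, while exclusion of air protects the hydroquinone monoether from oxidation.

Compound list
1 | 1-bromoeicosane | CCCCCCCCCCCCCCCCCCCCBr | starting material
2 | eicosyltriphenylphosphonium bromide | CCCCCCCCCCCCCCCCCCCC[P+](c1ccccc1)(c1ccccc1)c1ccccc1.[Br-] | intermediate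
3 | 3,5-dimethoxybenzaldehyde | COc1cc(C=O)cc(OC)c1 | starting material
4 | eicosylidenetriphenylphosphorane | CCCCCCCCCCCCCCCCCCCC=P(c1ccccc1)(c1ccccc1)c1ccccc1 | intermediate
5 | (Z)-1-(3,5-dimethoxyphenyl)heneicos-1-ene (Z isomer drawn; some E isomer expected) | CCCCCCCCCCCCCCCCCCC/C=C\c1cc(OC)cc(OC)c1 | intermediate
6 | 1-heneicosyl-3,5-dimethoxybenzene | CCCCCCCCCCCCCCCCCCCCCc1cc(OC)cc(OC)c1 | intermediate
7 | phthaloyl chloride | O=C(Cl)c1ccccc1C(Cl)=O | starting material
8 | phthaloyl peroxide | O=C1OOC(=O)c2ccccc12 | intermediate
9 | 2-[(2-heneicosyl-4,6-dimethoxyphenoxy)carbonyl]benzoic acid | CCCCCCCCCCCCCCCCCCCCCc1cc(OC)cc(OC)c1OC(=O)c1ccccc1C(=O)O | intermediate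
10 | 6-heneicosyl-2,4-dimethoxyphenol | CCCCCCCCCCCCCCCCCCCCCc1cc(OC)cc(OC)c1O | target

Total step count: 6.
Longest linear sequence: 5 steps (steps 1, 2, 3, 5, 6); step 4 is a one-step branch that supplies the oxidant.

Steps most likely to fail

1. Step 5. Site control may erode through competing attack at the C4–H between the two methoxyls. The still electron-rich product may be oxygenated a second time, or conversion may stall if the lipophilic substrate separates from the fluorinated medium. The fallback sets out from 6 and returns to the route at 10, and it also removes the need for 8. Vilsmeier–Haack formylation (POCl3, DMF, 0→60 °C) should attack the same position ortho to the chain and para to a methoxyl, giving [(2-heneicosyl-4,6-dimethoxyphenyl)methylidene]dimethylammonium chloride F1. Aqueous NaOAc hydrolysis should convert this to 2-heneicosyl-4,6-dimethoxybenzaldehyde F2. Baeyer–Villiger (Dakin-type) oxidation with mCPBA in CH2Cl2, where the electron-rich aryl group migrates, should then give 2-heneicosyl-4,6-dimethoxyphenyl formate F3. Hydrolysis of F3 with NaHCO3 in degassed THF/H2O should release 10.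

2. Step 6. The liberated electron-rich phenol may be oxidised by air towards a quinone in the basic aqueous medium, or cleavage may be slow because the soap-like carboxylate aggregates. The fallback sets out from 9 and returns at 10 by reductive instead of hydrolytic cleavage. Excess LiAlH4 in THF (0 °C→rt, then Rochelle-salt work-up) should reduce both the aryl ester and the acid, releasing the phenol under anhydrous, oxygen-free, reducing conditions with 1,2-benzenedimethanol as the co-product. This fallback makes no new compound on the way (F0).

3. Step 2. Ylide generation from the waxy, hygroscopic long-chain salt may be incomplete, and residual moisture may protonate the ylide, leaving aldehyde unconsumed. The fallback sets out from 1 and 3 and returns at 6, bypassing steps 1 to 3. Magnesium insertion into 1 (Mg, THF) should give eicosylmagnesium bromide F4, which should add to aldehyde 3. After a dilute HCl quench this gives racemic 1-(3,5-dimethoxyphenyl)heneicosan-1-ol F5. Benzylic hydrogenolysis (H2, Pd/C, EtOAc/AcOH, catalytic H2SO4) should then remove the hydroxyl group and its stereocentre to give 6.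

Further compounds
F1 | step 5 | [(2-heneicosyl-4,6-dimethoxyphenyl)methylidene]dimethylammonium chloride | CCCCCCCCCCCCCCCCCCCCCc1cc(OC)cc(OC)c1C=[N+](C)C.[Cl-]
F2 | step 5 | 2-heneicosyl-4,6-dimethoxybenzaldehyde | CCCCCCCCCCCCCCCCCCCCCc1cc(OC)cc(OC)c1C=O
F3 | step 5 | 2-heneicosyl-4,6-dimethoxyphenyl formate | CCCCCCCCCCCCCCCCCCCCCc1cc(OC)cc(OC)c1OC=O
F0 | step 6 | none | none
F4 | step 2 | eicosylmagnesium bromide | CCCCCCCCCCCCCCCCCCCC[Mg]Br
F5 | step 2 | 1-(3,5-dimethoxyphenyl)heneicosan-1-ol (racemic) | CCCCCCCCCCCCCCCCCCCCC(O)c1cc(OC)cc(OC)c1
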